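Its constants stand for no real mixture; the run is a simulation.

Each unit of J charged meets 2.00 units of E, so J is the limiting reagent, and the decision for the next run is which vessel gets this charge.

    J + E ⇌ J.E (K1 = 72 M⁻¹, k1 = 0.0059 M⁻¹ s⁻¹)
    J + E ⇌ Z (K2 = 25 M⁻¹, k2 = 0.0012 M⁻¹ s⁻¹)
    J + J.E ⇌ J.J.E, settled at all times (K3 = 230 M⁻¹)
    E + J.E → E.J.E (k4 = 2.7 × 10⁻⁴ M⁻¹ s⁻¹)

common to all: E 0.100 M

| charge | J | time | remark |
|---|---|---|---|
| eta | 0.050 M | 1.5 h | everything together in a closed stirred flask, run for 1.5 h |
| gamma | 0.050 M (fed, over 0.750 h) | 1.5 h | a stirred flask in which J is dosed at a steady rate over 0.750 h without added volume, worked up at 1.5 h |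
| zeta | 0.050 M |  | a single well-mixed tank run continuously and read at steady state, 1.5 h in it on average |
| delta | 0.050 M | 1.5 h | plug flow through a tube for 1.5 h, no back-mixing |

- the set-up with the highest share of J.E in all that became J.E or Z or E.J.E, at the outlet or at the end ("none" if the first two lie within 2 percentage points) (eta / gamma / zeta / delta / none)
- share of J.E in all that became J.E or Z or E.J.E, at the outlet or at the end, eta
- share of J.E in all that became J.E or Z or E.J.E, at the outlet or at the end, gamma
- share of J.E in all that became J.E or Z or E.J.E, at the outlet or at the end, zeta
- share of J.E in all that became J.E or Z or E.J.E, at the outlet or at the end, delta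

- percentages count the J that a species holds: one J.J.E counts as two
- J.E is meant together with its J.J.E
- the stated concentrations are those of everything mixed, before any reaction; amounts are the same in each set-up
- the feed brings no volume worth counting
- in an amount of J.E, one J.J.E counts as one J.E
- run time (eta): 1.5 h

The steps to J.E and to Z consume the same J and E at the same order, so their forward rates stand in the ratio of their constants at every moment of a run. I call that ratio the selectivity factor S, and it is 4.92. S over S plus one gives 83.1 %, the first-round share: the fraction of the forward flow from J and E that takes the step to J.E.

Now I put that answer back in and go round once more. Free J.E has a half-life of 7.1 h by step 4 alone with E at its charge, long against the run, and the rate constant of that step times that E times the run, which I call the exposure, is 0.146. With J standing at its charge, the balance of step 3 leaves a fraction 0.0800 of J.E free, the rest sitting as J.J.E, its resting state. That fraction holds while J stands at its charge, and with it the second round gives 82.1 %. I carry both rounds unchanged to each set-up, so I commit to that share for each, with no winner, and I leave the plain batch as it is.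

The forecast gave 86 % for eta, 86.3 % for gamma, 88.6 % for zeta and 86 % for delta, and chose zeta, saying “I counted shares by J held, with J.J.E as two”. My share stands lower than each of these, and I count one J.J.E as one J.E, as the conventions above state.

The flasks give 81.5 % for eta, 82.3 % for gamma, 81.9 % for zeta and 81.5 % for delta, so the answer is none, and the batch stays. Delta stands 1.6 percentage points below the first-round share. The neighbour is delta charged with 0.40 M of E. E enters both forward rates, so the first-round share remains 83.1 %, but the exposure grows to 0.583, and the second round, with the same free fraction, gives 79.2 %. That flask gives 61.1 %, with J.E at 53.1 %, E.J.E at 19.1 % and Z at 14.7 % of the J charged. J.E and E.J.E together make 83.1 % of what reacted. At its end, free J is 2.2 % of the charge and J.J.E holds 21.8 %.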